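**Retrosynthetic overview**

- The strategy rests on the only two stereocentres, C2 of unit 1 and C2'' of unit 2. Each is the benzylic O1–C2 ether carbon of a ring C (pyranone) and lies β to the C4 ketone, so each is a latent chalcone β-carbon that can be installed after the hindered C2'–C8'' biaryl bond exists.
- The target is traced back, through removal of three O-benzyl groups, to a tri-O-benzyl biflavanone. Cutting O1–C2 and O1''–C2'' together gives a bis(2'-hydroxychalcone) with one free phenol on each ring A.
- The unit-1 enone comes from Claisen–Schmidt condensation of a biaryl chalcone aldehyde with a mono-benzylated acetophenone. The C2'–C8'' bond comes from Suzuki–Miyaura coupling of the unit-2 iodo-chalcone with a formyl arylboronate (ring B of unit 1).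
- Ring order: the four benzene rings are bought. The unit-2 enone is made first, then the biaryl bond, then the unit-1 enone. Both rings C close together at the end, followed only by hydrogenolysis.

Key step: step 8

Assumption: the biaryl axis carries no descriptor in the target and is left uncontrolled (axis isomers are carried together), and the thiourea pseudoenantiomer that leads to the S sense at both centres is assigned by a test reaction.

**Route**

Step 1
Reactants: 1 2',6'-dihydroxy-4'-methoxyacetophenone
Product: 2 2'-benzyloxy-6'-hydroxy-4'-methoxyacetophenone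
Conditions: BnBr (1.05 equiv), K2CO3, acetone, reflux
Reagents that add atoms: benzyl bromide, BrCc1ccccc1
Why: Williamson O-alkylation of the symmetric diol, in which one hydroxyl is alkylated and the hydroxyl left in 2 is locked in a hydrogen bond to the acetyl oxygen and is far less nucleophilic, so one equivalent of bromide should stop at the monoether.

Step 2
Reactants: 2 2'-benzyloxy-6'-hydroxy-4'-methoxyacetophenone
Product: 3 6'-benzyloxy-2'-hydroxy-3'-iodo-4'-methoxyacetophenone
Conditions: BnMe3N+ ICl2− (1.05 equiv), NaHCO3, CH2Cl2/MeOH, rt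
Reagents that add atoms: benzyltrimethylammonium dichloroiodate, C[N+](C)(C)Cc1ccccc1.Cl[I-]Cl
Why: Electrophilic aromatic iodination of a phenol, which this reagent with bicarbonate delivers next to the free hydroxyl, so C3' between OH and OMe should be substituted rather than C5', which is flanked by two ether groups and has no adjacent phenol.

Step 3
Reactants: 4 syringaldehyde (4-hydroxy-3,5-dimethoxybenzaldehyde)
Product: 5 4-benzyloxy-3,5-dimethoxybenzaldehyde
Conditions: BnBr, K2CO3, DMF, 60 °C
Reagents that add atoms: benzyl bromide, BrCc1ccccc1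
Why: Williamson etherification of the single phenol, the non-enolisable aldehyde being untouched by carbonate base.

Step 4
Reactants: 3 6'-benzyloxy-2'-hydroxy-3'-iodo-4'-methoxyacetophenone; 5 4-benzyloxy-3,5-dimethoxybenzaldehyde
Product: 7 iodo-chalcone of unit 2 (E-enone), via aldol adduct 6 (not isolated)
Conditions: KOH (50% aq.), EtOH, 0 °C to rt; then ice-cold dilute HCl to pH 5–6
Reagents that add atoms: none
Why: Claisen–Schmidt condensation, in which the potassium enolate of the methyl ketone adds to the non-enolisable aldehyde and aldol 6 loses water by an E1cB path to the conjugated E-enone, which stays open as its phenoxide in strong base and is released by a cold, barely acidic work-up while the aryl iodide and benzyl ethers are inert to hydroxide.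

Step 5
Reactants: 8 2-bromo-3,4-dimethoxybenzaldehyde
Product: 9 3,4-dimethoxy-2-(4,4,5,5-tetramethyl-1,3,2-dioxaborolan-2-yl)benzaldehyde
Conditions: B2pin2, PdCl2(dppf) (cat.), KOAc, 1,4-dioxane, 90 °C
Reagents that add atoms: bis(pinacolato)diboron, CC1(C)OB(OC1(C)C)B1OC(C)(C)C(C)(C)O1
Why: Miyaura borylation, in which zerovalent palladium formed from PdCl2(dppf) inserts into the C–Br bond and the acetate-ligated aryl complex transmetalates with the diboron, the weak base KOAc sparing the aldehyde and keeping the product from coupling with unreacted bromide.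

Step 6
Reactants: 7 iodo-chalcone of unit 2; 9 3,4-dimethoxy-2-(4,4,5,5-tetramethyl-1,3,2-dioxaborolan-2-yl)benzaldehyde
Product: 10 biaryl chalcone aldehyde (C2'–C8'' bond in place)
Conditions: Pd(OAc)2 (cat.), SPhos (2-dicyclohexylphosphino-2',6'-dimethoxybiphenyl), K3PO4, degassed toluene/H2O, 90 °C
Reagents that add atoms: none
Why: Suzuki–Miyaura coupling, in which the bulky electron-rich biarylphosphine gives a monoligated zerovalent palladium species able to insert into the di-ortho-substituted C–I bond and to eliminate a tetra-ortho-substituted biaryl, while phenoxide, aldehyde, enone and benzyl ethers tolerate phosphate base and any partial closure of the hydroxy-enone is undone by the hydroxide of step 7.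

Step 7
Reactants: 10 biaryl chalcone aldehyde; 2 2'-benzyloxy-6'-hydroxy-4'-methoxyacetophenone
Product: 12 tribenzyl bis(2'-hydroxychalcone), via aldol adduct 11 (not isolated)
Conditions: KOH (50% aq.), EtOH/THF, 0 °C to rt; then ice-cold dilute HCl to pH 5–6
Reagents that add atoms: none
Why: Second Claisen–Schmidt condensation, in which 2 is the only partner with an enolisable methyl ketone and 10 carries the only aldehyde, far more electrophilic than the electron-rich enone already present, so aldol 11 should form and dehydrate to the E-enone while both chalcones persist as phenoxides until the cold acidification.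

Step 8
Reactants: 12 tribenzyl bis(2'-hydroxychalcone)
Product: 15 (2S,2''S)-tri-O-benzyl biflavanone, via unit-1-closed monoflavanone 13 (not isolated), via unit-2-closed monoflavanone 14 (not isolated)
Conditions: 1-[3,5-bis(trifluoromethyl)phenyl]-3-(6'-methoxycinchonan-9-yl)thiourea (20 mol%; 9-epi-quinine or 9-epi-quinidine series, whichever gives 15), toluene, −20 °C to 0 °C; cold filtration through silica to remove the catalyst
Reagents that add atoms: none
Why: Proposed new method: the quinuclidine nitrogen of the catalyst acts as a general base on the one free 2'-hydroxyl of each chalcone while the thiourea N–H pair binds the enone carbonyl, the phenol oxygen adds to the β-carbon and the enol is protonated, so that O1–C2 of unit 1 and O1''–C2'' of unit 2 form in the same operation by way of the monoclosed species 13 and 14. The closest known reaction type is the cinchona-thiourea-catalysed enantioselective intramolecular oxa-Michael cyclisation of 2'-hydroxyaryl enones to single flavanones, best established when the enone bears an activating α-ester, together with the enzymatic chalcone isomerase reaction; the closure of two non-activated 6'-alkoxy chalcones held in one biaryl is the untested extension. Each ring C (the pyranone of unit 1 and that of unit 2) closes in the 6-endo-trig mode. C2 and C2'' are each set S by the catalyst alone, which exposes one face of each β-carbon, the two enones lying on different rings on either side of the biaryl bond and being treated as independent substrates. The step needs enantiofacial selectivity over the uncatalysed racemic closure, which low temperature and the apolar solvent hold back while the 6'-benzyloxy groups twist the aryl ketones out of conjugation and make the chalcones reactive enough for amine catalysis; the regiochemistry (8''-aryl and not 6''-aryl in unit 2) is secured by the substrate, since each ring A has a single free phenol, the one next to the biaryl carbon, the other being a benzyl ether. The 5-O-benzyl products lack the chelated 5-hydroxyl that favours retro-oxa-Michael opening, so the new centres should persist once the basic catalyst is removed.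

Step 9
Reactants: 15 (2S,2''S)-tri-O-benzyl biflavanone
Product: 16 target CNP0229789.1
Conditions: H2 (1 atm), Pd/C (10% palladium metal on carbon), EtOAc, rt
Reagents that add atoms: none
Why: Catalytic hydrogenolysis of the three aryl benzyl ethers under neutral conditions, which releases toluene and should leave the aryl ketones and the O1–C2 bonds intact at atmospheric pressure, so neither flavanone ring opens by retro-oxa-Michael reaction and both S centres are kept.

**Compound list**

1 | 2',6'-dihydroxy-4'-methoxyacetophenone | CC(=O)c1c(O)cc(OC)cc1O | starting material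
2 | 2'-benzyloxy-6'-hydroxy-4'-methoxyacetophenone | CC(=O)c1c(O)cc(OC)cc1OCc1ccccc1 | intermediate
3 | 6'-benzyloxy-2'-hydroxy-3'-iodo-4'-methoxyacetophenone | CC(=O)c1c(O)c(I)c(OC)cc1OCc1ccccc1 | intermediate
4 | syringaldehyde (4-hydroxy-3,5-dimethoxybenzaldehyde) | COc1cc(C=O)cc(OC)c1O | starting material
5 | 4-benzyloxy-3,5-dimethoxybenzaldehyde | COc1cc(C=O)cc(OC)c1OCc1ccccc1 | intermediate
6 | aldol adduct, racemic 1-(6-benzyloxy-2-hydroxy-3-iodo-4-methoxyphenyl)-3-(4-benzyloxy-3,5-dimethoxyphenyl)-3-hydroxypropan-1-one | O=C(CC(O)c1cc(OC)c(OCc2ccccc2)c(OC)c1)c1c(O)c(I)c(OC)cc1OCc1ccccc1 | intermediate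
7 | iodo-chalcone of unit 2, (E)-1-(6-benzyloxy-2-hydroxy-3-iodo-4-methoxyphenyl)-3-(4-benzyloxy-3,5-dimethoxyphenyl)prop-2-en-1-one | O=C(/C=C/c1cc(OC)c(OCc2ccccc2)c(OC)c1)c1c(O)c(I)c(OC)cc1OCc1ccccc1 | intermediate
8 | 2-bromo-3,4-dimethoxybenzaldehyde | COc1ccc(C=O)c(Br)c1OC | starting material
9 | 3,4-dimethoxy-2-(4,4,5,5-tetramethyl-1,3,2-dioxaborolan-2-yl)benzaldehyde | COc1ccc(C=O)c(B2OC(C)(C)C(C)(C)O2)c1OC | intermediate
10 | biaryl chalcone aldehyde, 2-[4-benzyloxy-3-[(E)-3-(4-benzyloxy-3,5-dimethoxyphenyl)prop-2-enoyl]-2-hydroxy-6-methoxyphenyl]-3,4-dimethoxybenzaldehyde (axis undefined) | O=C(/C=C/c1cc(OC)c(OCc2ccccc2)c(OC)c1)c1c(O)c(-c2c(C=O)ccc(OC)c2OC)c(OC)cc1OCc1ccccc1 | intermediate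
11 | aldol adduct of 10 and 2, 1-(2-benzyloxy-6-hydroxy-4-methoxyphenyl)-3-hydroxy-3-[2-[4-benzyloxy-3-[(E)-3-(4-benzyloxy-3,5-dimethoxyphenyl)prop-2-enoyl]-2-hydroxy-6-methoxyphenyl]-3,4-dimethoxyphenyl]propan-1-one (carbinol carbon racemic) | O=C(/C=C/c1cc(OC)c(OCc2ccccc2)c(OC)c1)c1c(O)c(-c2c(C(O)CC(=O)c3c(O)cc(OC)cc3OCc3ccccc3)ccc(OC)c2OC)c(OC)cc1OCc1ccccc1 | intermediate
12 | tribenzyl bis(2'-hydroxychalcone), (E)-1-(2-benzyloxy-6-hydroxy-4-methoxyphenyl)-3-[2-[4-benzyloxy-3-[(E)-3-(4-benzyloxy-3,5-dimethoxyphenyl)prop-2-enoyl]-2-hydroxy-6-methoxyphenyl]-3,4-dimethoxyphenyl]prop-2-en-1-one | O=C(/C=C/c1cc(OC)c(OCc2ccccc2)c(OC)c1)c1c(O)c(-c2c(/C=C/C(=O)c3c(O)cc(OC)cc3OCc3ccccc3)ccc(OC)c2OC)c(OC)cc1OCc1ccccc1 | intermediate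
13 | unit-1-closed monoflavanone: (2S)-5-benzyloxy-7-methoxyflavanone of unit 1 whose ring B carries at C2' the still open chalcone of unit 2 | COc1cc(OCc2ccccc2)c2c(c1)O[C@H](c1ccc(OC)c(OC)c1-c1c(OC)cc(OCc3ccccc3)c(C(=O)/C=C/c3cc(OC)c(OCc4ccccc4)c(OC)c3)c1O)CC2=O | intermediate
14 | unit-2-closed monoflavanone: (2''S)-8''-aryl-5''-benzyloxy-7''-methoxyflavanone of unit 2 whose 8''-aryl ring carries the still open chalcone of unit 1 | O=C(/C=C/c1ccc(OC)c(OC)c1-c1c(OC)cc(OCc2ccccc2)c2c1O[C@H](c1cc(OC)c(OCc3ccccc3)c(OC)c1)CC2=O)c1c(O)cc(OC)cc1OCc1ccccc1 | intermediate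
15 | (2S,2''S)-tri-O-benzyl biflavanone, (2S)-5-benzyloxy-2-[2-[(2S)-5-benzyloxy-2-(4-benzyloxy-3,5-dimethoxyphenyl)-7-methoxy-4-oxochroman-8-yl]-3,4-dimethoxyphenyl]-7-methoxychroman-4-one | COc1cc(OCc2ccccc2)c2c(c1)O[C@H](c1ccc(OC)c(OC)c1-c1c(OC)cc(OCc3ccccc3)c3c1O[C@H](c1cc(OC)c(OCc4ccccc4)c(OC)c1)CC3=O)CC2=O | intermediate
16 | CNP0229789.1, (2S)-5-hydroxy-2-[2-[(2S)-5-hydroxy-2-(4-hydroxy-3,5-dimethoxyphenyl)-7-methoxy-4-oxochroman-8-yl]-3,4-dimethoxyphenyl]-7-methoxychroman-4-one | COc1cc(O)c2c(c1)O[C@H](c1ccc(OC)c(OC)c1-c1c(OC)cc(O)c3c1O[C@H](c1cc(OC)c(O)c(OC)c1)CC3=O)CC2=O | target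

**Step count and risks**

Total step count: 9 steps. Longest linear sequence: 7 steps (steps 1, 2, 4, 6, 7, 8, 9, from 1 to 16).

Steps most likely to fail:

1. Step 8 (the proposed new method). The uncatalysed closure, or closure by the amine acting without the hydrogen-bonded organisation, may outrun the selective pathway and give poor facial selectivity at one or both β-carbons. The fixed biaryl axis may also create matched and mismatched substrate–catalyst pairs, or turnover may stall at low temperature. The fallback uses known chemistry, sets out from 12 and returns at 15. Bis-chalcone 12 would be closed without stereocontrol by the classical chalcone–flavanone isomerisation (NaOAc, EtOH, reflux) to the stereoisomer mixture of tri-O-benzyl biflavanones F1. The (2S,2''S) isomer 15 would then be separated by preparative HPLC on a chiral stationary phase (amylose tris(3,5-dimethylphenylcarbamate)). The unwanted stereoisomers can be reopened with KOH in EtOH to 12 and recycled.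

2. Step 6. Transmetalation at the doubly ortho-substituted boron may be slow, so that protodeboronation of the formyl boronate and reduction of the iodide take over. Forcing conditions are limited by base-induced closure or retro-aldol cleavage of the enone partner. The fallback sets out from 8 and 3 and returns at 10, forming the biaryl bond before any enone exists and with the aldehyde masked, so that stronger base and higher temperature can be used. Aldehyde 8 would be converted with ethylene glycol and TsOH (toluene, azeotropic removal of water) into 2-(2-bromo-3,4-dimethoxyphenyl)-1,3-dioxolane F2. Bromine–lithium exchange (n-BuLi, THF, −78 °C) and quenching with 2-isopropoxy-4,4,5,5-tetramethyl-1,3,2-dioxaborolane would give the acetal boronate 2-[6-(1,3-dioxolan-2-yl)-2,3-dimethoxyphenyl]-4,4,5,5-tetramethyl-1,3,2-dioxaborolane F3. Suzuki–Miyaura coupling of F3 with iodoacetophenone 3 (Pd(OAc)2, SPhos, K3PO4 or Ba(OH)2, dioxane/H2O, 100 °C) would give the biaryl acetophenone acetal 1-[6-benzyloxy-3-[6-(1,3-dioxolan-2-yl)-2,3-dimethoxyphenyl]-2-hydroxy-4-methoxyphenyl]ethanone F4. Claisen–Schmidt condensation of F4 with 5 (KOH, EtOH) would give the chalcone acetal F5, and brief dilute HCl in THF at 0 °C would unmask the aldehyde to give 10.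

3. Step 7. The ketone enolate may add in conjugate fashion to the enone already present, hydroxide may scramble that enone by retro-aldol cleavage, or the rings may close prematurely at the acidification. The fallback sets out from 2 and returns at 12, replacing the hydroxide condensation by a neutral Wittig olefination of the aldehyde. Acetophenone 2 would be brominated at the methyl group (CuBr2, EtOAc/CHCl3, reflux) to 2-bromo-1-(2-benzyloxy-6-hydroxy-4-methoxyphenyl)ethanone F6. PPh3 in toluene would give the phosphonium bromide F7, and aqueous Na2CO3 the stabilised acyl ylide F8. Heating F8 with aldehyde 10 in toluene should attack only the aldehyde and give the E-enone of 12 directly.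

**Further compounds**

F1 | step 8 | tri-O-benzyl biflavanone as the mixture of stereoisomers at C2 and C2'' | COc1cc(OCc2ccccc2)c2c(c1)OC(c1ccc(OC)c(OC)c1-c1c(OC)cc(OCc3ccccc3)c3c1OC(c1cc(OC)c(OCc4ccccc4)c(OC)c1)CC3=O)CC2=O
F2 | step 6 | 2-(2-bromo-3,4-dimethoxyphenyl)-1,3-dioxolane | COc1ccc(C2OCCO2)c(Br)c1OC
F3 | step 6 | 2-[6-(1,3-dioxolan-2-yl)-2,3-dimethoxyphenyl]-4,4,5,5-tetramethyl-1,3,2-dioxaborolane | COc1ccc(C2OCCO2)c(B2OC(C)(C)C(C)(C)O2)c1OC
F4 | step 6 | 1-[6-benzyloxy-3-[6-(1,3-dioxolan-2-yl)-2,3-dimethoxyphenyl]-2-hydroxy-4-methoxyphenyl]ethanone | CC(=O)c1c(O)c(-c2c(C3OCCO3)ccc(OC)c2OC)c(OC)cc1OCc1ccccc1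
F5 | step 6 | chalcone acetal, (E)-1-[6-benzyloxy-3-[6-(1,3-dioxolan-2-yl)-2,3-dimethoxyphenyl]-2-hydroxy-4-methoxyphenyl]-3-(4-benzyloxy-3,5-dimethoxyphenyl)prop-2-en-1-one | O=C(/C=C/c1cc(OC)c(OCc2ccccc2)c(OC)c1)c1c(O)c(-c2c(C3OCCO3)ccc(OC)c2OC)c(OC)cc1OCc1ccccc1
F6 | step 7 | 2-bromo-1-(2-benzyloxy-6-hydroxy-4-methoxyphenyl)ethanone | O=C(CBr)c1c(O)cc(OC)cc1OCc1ccccc1
F7 | step 7 | [2-(2-benzyloxy-6-hydroxy-4-methoxyphenyl)-2-oxoethyl]triphenylphosphonium bromide | O=C(C[P+](c1ccccc1)(c1ccccc1)c1ccccc1)c1c(O)cc(OC)cc1OCc1ccccc1.[Br-]
F8 | step 7 | 1-(2-benzyloxy-6-hydroxy-4-methoxyphenyl)-2-(triphenylphosphoranylidene)ethanone | O=C(C=P(c1ccccc1)(c1ccccc1)c1ccccc1)c1c(O)cc(OC)cc1OCc1ccccc1
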